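The route rests on cutting the bond between the ring A benzylic CH2 and C5 of the piperazine. The ten-atom strap CH2–ring B–O–ring A–CH2 spans C2 and C5 of the six-membered diaza ring. It can lie on only one face, so closure must give the cis isomer, and the key step exploits this. A lithium aza-enolate at the glycine carbon of a cyclo(Gly-L-Tyr) bis-lactim ether displaces a ring A benzylic bromide. One operation thus creates the C–C bond, the 14-membered para/meta-cyclophane and the second (S) stereocentre. The precursor is the (S)-3,6-dimethoxy-2,5-dihydropyrazine whose tyrosine oxygen already carries the 2-benzyloxy-5-(bromomethyl)phenyl ring.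

Key step: step 8

Assumption: the guanine tautomer is taken as drawn in the target, and forms of a numbered compound that differ only by protonation (imidate or ammonium salts before neutralisation) are not numbered separately.

Step 1
Reactants: 1 4-borono-L-phenylalanine
Product: 2 methyl (S)-2-amino-3-(4-boronophenyl)propanoate hydrochloride
Conditions: SOCl2, MeOH, 0 °C to 40 °C
Reagents that add atoms: methanol, CO; thionyl chloride, O=S(Cl)Cl (source of the chloride counter-ion)
Why: Fischer esterification under HCl generated from SOCl2 and MeOH is routine for amino acids, the protonated amine shields the α-carbon from epimerisation, and the arylboronic acid, at most transiently esterified, returns on work-up.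

Step 2
Reactants: 2 methyl (S)-2-amino-3-(4-boronophenyl)propanoate hydrochloride; 3 N-Boc-glycine N-hydroxysuccinimide ester
Product: 4 Boc-Gly-L-Phe(4-B(OH)2)-OMe
Conditions: Et3N, DMF, 0 °C to rt
Reagents that add atoms: none
Why: Aminolysis of an N-hydroxysuccinimide active ester forms the peptide bond without a coupling reagent, the achiral glycine acyl donor excludes any oxazolone racemisation, and glycine is placed at the N terminus so that the amine freed later beside an aldehyde is achiral.

Step 3
Reactants: 4 Boc-Gly-L-Phe(4-B(OH)2)-OMe; 5 4-(benzyloxy)-3-hydroxybenzaldehyde (ring A, used in excess)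
Product: 6 Boc-Gly-L-Tyr(O-aryl)-OMe in which aryl is 2-(benzyloxy)-5-formylphenyl
Conditions: Cu(OAc)2 (50 mol %), pyridine, 4 Å MS, O2 (1 atm), CH2Cl2, rt
Reagents that add atoms: none
Why: Chan–Lam–Evans O-arylation runs at room temperature with only pyridine as base while O2 keeps the copper divalent, so stereocentre, ester and aldehyde are untouched; the unhindered para-alkyl boronic acid is paired with the ortho-alkoxyphenol, which avoids a hot carbonate-based Ullmann coupling that could epimerise the amino ester.

Step 4
Reactants: 6 Boc-Gly-L-Tyr(O-aryl)-OMe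
Product: 8 (S)-3-{4-[2-(benzyloxy)-5-formylphenoxy]benzyl}piperazine-2,5-dione, via free amine 7 (not isolated)
Conditions: TFA, CH2Cl2, 0 °C to rt; evaporate; Et3N, MeOH (0.02 M), 40 °C
Reagents that add atoms: none
Why: Boc acidolysis followed by 6-exo-trig aminolysis of the methyl ester is the standard diketopiperazine closure, and because the amine that meets the aldehyde is that of glycine, reversible imine formation cannot labilise the stereocentre and drains into the irreversible lactamisation.

Step 5
Reactants: 8 (S)-diketopiperazine aldehyde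
Product: 9 4-(benzyloxy)-3-(4-{[(2S)-3,6-dimethoxy-2,5-dihydropyrazin-2-yl]methyl}phenoxy)benzaldehyde
Conditions: Me3OBF4 (3 equiv), CH2Cl2, rt, Ar; cold aq Na2CO3 quench
Reagents that add atoms: trimethyloxonium tetrafluoroborate, C[O+](C)C.F[B-](F)(F)F
Why: Meerwein O-alkylation of both lactams gives the bis-lactim ether without touching C2–H, and it is run at the aldehyde oxidation level because a free benzylic alcohol would itself be methylated, whereas any O-methylated aldehyde reverts on the basic quench.

Step 6
Reactants: 9 bis-lactim ether aldehyde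
Product: 10 [4-(benzyloxy)-3-(4-{[(2S)-3,6-dimethoxy-2,5-dihydropyrazin-2-yl]methyl}phenoxy)phenyl]methanol
Conditions: NaBH4, MeOH–THF, 0 °C
Reagents that add atoms: none
Why: Borohydride reduction of an aromatic aldehyde is fast at 0 °C, whereas neutral, unprotonated lactim ethers are inert to NaBH4 in this basic medium.

Step 7
Reactants: 10 bis-lactim ether benzylic alcohol
Product: 11 (2S)-2-{4-[2-(benzyloxy)-5-(bromomethyl)phenoxy]benzyl}-3,6-dimethoxy-2,5-dihydropyrazine
Conditions: CBr4, PPh3, 2,6-lutidine (buffer, 0.2 equiv), CH2Cl2, −20 to 0 °C; rapid filtration through neutral alumina; used at once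
Reagents that add atoms: carbon tetrabromide, BrC(Br)(Br)Br
Why: The Appel reaction turns the primary benzylic alcohol into the bromide under essentially neutral conditions that spare the acid-labile lactim ethers, and the p-alkoxybenzylic bromide is not stored because it ionises easily and could alkylate the imidate nitrogens.

Step 8
Reactants: 11 bis-lactim ether benzylic bromide
Product: 13 bridged (2S,5S) bis-lactim ether cyclophane, via lithium aza-enolate 12 (not isolated)
Conditions: LiN(i-Pr)2 (preformed solution, 1.05 equiv, dropwise), THF (1–2 mM in 11), −78 °C, then slowly to −20 °C; pH 7 phosphate buffer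
Reagents that add atoms: none
Why: Proposed new method: LiN(i-Pr)2 abstracts one proton from the unsubstituted C5H2 of the dihydropyrazine to give the planar lithium aza-enolate 12, and on slow warming its C5 carbon displaces bromide from the ring A CH2Br carbon by SN2. The closest known reaction type is the intermolecular Schöllkopf alkylation of lithiated bis-lactim ethers with benzylic halides, with enolate alkylations that bridge C3 and C6 of diketopiperazines as a second relative; only the macrocyclic, cyclophane-forming use is new. The one ring formed closes 14-exo-tet with the bromide outside the ring, and the attack runs along the C5 p orbital, which is parallel to the pseudoaxial C2–CH2 bond of the folded arylmethyl side chain, so strap and orbital point the same way. The new C5 stereocentre is controlled by the tether: it is anchored at (S)-C2 on one face and is too short to wrap round the ring, so closure can only give the cis-(2S,5S) product, while the normal trans preference can show itself only in intermolecular alkylation, which the high dilution holds back. The step needs site-selective deprotonation, since loss of C2–H would erode enantiopurity (never the cis relationship); the less substituted, more accessible glycine CH2, a bare 1.05 equiv of hindered base and −78 °C secure it. C- rather than N-alkylation is the rule for these anions, no other acidic proton is present, and the p-alkoxybenzylic bromide is reactive enough to be captured well below 0 °C.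

Step 9
Reactants: 13 bridged bis-lactim ether cyclophane
Product: 15 N,N'-di-Boc O-benzyl (2S,5S)-piperazine cyclophane, via free piperazine 14 (not isolated)
Conditions: HBF4·OEt2 (2.1 equiv), CH2Cl2, −20 °C; NaBH4 (excess), abs. EtOH, 0 °C to rt; then aq NaHCO3, Boc2O, THF, rt
Reagents that add atoms: di-tert-butyl dicarbonate, CC(C)(C)OC(=O)OC(=O)OC(C)(C)C
Why: Borch-type reduction, in which protonation by an acid with a non-nucleophilic counter-ion makes each lactim ether an iminium-like imidate salt that takes up hydride, loses methanol and takes up a second hydride to give CH2–NH; C2 and C5 cannot epimerise through transient imine or enamine forms because the strap admits only the cis arrangement, and Boc2O caps both amines in the same flask.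

Step 10
Reactants: 15 N,N'-di-Boc O-benzyl cyclophane
Product: 16 N,N'-di-Boc (2S,5S)-piperazine cyclophane phenol
Conditions: H2 (1 atm), 10% Pd/C, EtOAc–MeOH, rt
Reagents that add atoms: none
Why: Catalytic hydrogenolysis cleaves only the benzyl aryl ether, since the diaryl ether, the carbamates and the homobenzylic C–N bonds are inert under these conditions.

Step 11
Reactants: 16 N,N'-di-Boc cyclophane phenol
Product: 17 N,N'-di-Boc cyclophane salicylaldehyde (CHO on ring A ortho to OH)
Conditions: MgCl2 (anhydrous), Et3N, (CH2O)n, MeCN, reflux; dilute citric acid work-up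
Reagents that add atoms: paraformaldehyde (as formaldehyde), C=O
Why: Casnati–Skattebøl ortho-formylation proceeds through the magnesium phenoxide, which delivers formaldehyde only ortho to oxygen, and ring A has a single free ortho position (the other carries the aryloxy group, para carries the CH2), so only one regioisomer can form, while the Boc groups keep the amines out of Mannich chemistry.

Step 12
Reactants: 17 N,N'-di-Boc cyclophane salicylaldehyde; 18 2,5,6-triaminopyrimidin-4(3H)-one dihydrochloride
Product: 20 N,N'-di-Boc-guanipiperazine A, via Schiff base 19 (not isolated)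
Conditions: NaOAc, DMSO, Ar, 50 °C; then I2 (1.1 equiv), 50 °C
Reagents that add atoms: none
Why: Traube-type purine annulation, in which the most nucleophilic 5-amino group gives the salicylaldimine 19 and the 6-amino group adds to its C=N; because an aldehyde lies two electrons below the purine oxidation level, I2 is added to dehydrogenate the cyclic aminal, the ring A phenol offers no free ortho or para position for iodination, and the acetate buffer protects the Boc groups.

Step 13
Reactants: 20 N,N'-di-Boc-guanipiperazine A
Product: 21 guanipiperazine A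
Conditions: TFA, CH2Cl2, 0 °C to rt; evaporate; aq NH3 to pH 9, reversed-phase purification
Reagents that add atoms: none
Why: Acidolysis of both tert-butyl carbamates (loss of isobutene and CO2) touches no other bond, and neutralisation releases the free base with both (S) stereocentres unchanged.

Compound list
1 | 4-borono-L-phenylalanine | N[C@@H](Cc1ccc(B(O)O)cc1)C(=O)O | starting material
2 | methyl (S)-2-amino-3-(4-boronophenyl)propanoate hydrochloride | Cl.N[C@@H](Cc1ccc(B(O)O)cc1)C(=O)OC | intermediate
3 | N-Boc-glycine N-hydroxysuccinimide ester | CC(C)(C)OC(=O)NCC(=O)ON1C(=O)CCC1=O | starting material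
4 | Boc-Gly-L-Phe(4-B(OH)2)-OMe | CC(C)(C)OC(=O)NCC(=O)N[C@@H](Cc1ccc(B(O)O)cc1)C(=O)OC | intermediate
5 | 4-(benzyloxy)-3-hydroxybenzaldehyde | O=Cc1ccc(OCc2ccccc2)c(O)c1 | starting material
6 | Boc-Gly-L-Tyr[O-(2-benzyloxy-5-formylphenyl)]-OMe | CC(C)(C)OC(=O)NCC(=O)N[C@@H](Cc1ccc(Oc2cc(C=O)ccc2OCc2ccccc2)cc1)C(=O)OC | intermediate
7 | H-Gly-L-Tyr[O-(2-benzyloxy-5-formylphenyl)]-OMe, free amine | NCC(=O)N[C@@H](Cc1ccc(Oc2cc(C=O)ccc2OCc2ccccc2)cc1)C(=O)OC | intermediate
8 | (S)-3-{4-[2-(benzyloxy)-5-formylphenoxy]benzyl}piperazine-2,5-dione | O=C1N[C@@H](Cc2ccc(Oc3cc(C=O)ccc3OCc3ccccc3)cc2)C(=O)NC1 | intermediate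
9 | (2S) bis-lactim ether aldehyde | COC1=N[C@@H](Cc2ccc(Oc3cc(C=O)ccc3OCc3ccccc3)cc2)C(OC)=NC1 | intermediate
10 | (2S) bis-lactim ether benzylic alcohol | COC1=N[C@@H](Cc2ccc(Oc3cc(CO)ccc3OCc3ccccc3)cc2)C(OC)=NC1 | intermediate
11 | (2S) bis-lactim ether benzylic bromide (key-step precursor) | COC1=N[C@@H](Cc2ccc(Oc3cc(CBr)ccc3OCc3ccccc3)cc2)C(OC)=NC1 | intermediate
12 | C5-lithiated aza-enolate of 11 | [Li+].COC1=N[C@@H](Cc2ccc(Oc3cc(CBr)ccc3OCc3ccccc3)cc2)C(OC)=N[CH-]1 | intermediate
13 | bridged (2S,5S) bis-lactim ether cyclophane (key-step product) | c1ccccc1COc1ccc2cc1Oc1ccc(cc1)C[C@H]1C(OC)=N[C@H](C(OC)=N1)C2 | intermediate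
14 | O-benzyl (2S,5S)-piperazine cyclophane, free diamine | c1ccccc1COc1ccc2cc1Oc1ccc(cc1)C[C@H]1CN[C@H](CN1)C2 | intermediate
15 | N,N'-di-Boc O-benzyl (2S,5S)-piperazine cyclophane | c1ccccc1COc1ccc2cc1Oc1ccc(cc1)C[C@H]1CN(C(=O)OC(C)(C)C)[C@H](CN1C(=O)OC(C)(C)C)C2 | intermediate
16 | N,N'-di-Boc (2S,5S)-piperazine cyclophane phenol | Oc1ccc2cc1Oc1ccc(cc1)C[C@H]1CN(C(=O)OC(C)(C)C)[C@H](CN1C(=O)OC(C)(C)C)C2 | intermediate
17 | N,N'-di-Boc cyclophane salicylaldehyde | O=Cc1cc2cc(c1O)Oc1ccc(cc1)C[C@H]1CN(C(=O)OC(C)(C)C)[C@H](CN1C(=O)OC(C)(C)C)C2 | intermediate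
18 | 2,5,6-triaminopyrimidin-4(3H)-one dihydrochloride | Cl.Cl.Nc1nc(N)c(N)c(=O)[nH]1 | starting material
19 | (E)-5-(arylideneamino)-2,6-diaminopyrimidin-4(3H)-one Schiff base of 17 | Nc1nc(N)c(/N=C/c2cc3cc(c2O)Oc2ccc(cc2)C[C@H]2CN(C(=O)OC(C)(C)C)[C@H](CN2C(=O)OC(C)(C)C)C3)c(=O)[nH]1 | intermediate
20 | N,N'-di-Boc-guanipiperazine A | Nc1nc2nc(-c3cc4cc(c3O)Oc3ccc(cc3)C[C@H]3CN(C(=O)OC(C)(C)C)[C@H](CN3C(=O)OC(C)(C)C)C4)[nH]c2c(=O)[nH]1 | intermediate
21 | guanipiperazine A | Nc1nc2nc(-c3cc4cc(c3O)Oc3ccc(cc3)C[C@H]3CN[C@H](CN3)C4)[nH]c2c(=O)[nH]1 | target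

Total step count: 13. Longest linear sequence: 13 (1 to 21; compounds 3, 5 and 18 are purchased).

Steps most likely to fail

1. Step 8 (the labelled step).
- What may go wrong: ring closure may be too slow for the strained strap, so that intermolecular alkylation to chains and cyclic dimers takes over. Proton shuffling between C5 and C2 of the anion may erode enantiopurity, and the base may consume the benzylic bromide.
- Fallback, known chemistry only, from 5 back to 15: both stereocentres are taken from L-configured amino acid units and the macrocycle is closed at the diaryl ether oxygen instead. Aldehyde 5 is condensed with methyl 2-(Boc-amino)-2-(dimethoxyphosphoryl)acetate (DBU, CH2Cl2; Horner–Wadsworth–Emmons) to the (Z)-dehydroamino ester F1. Hydrogenation with [Rh(cod)((S,S)-Et-DuPhos)]BF4 gives the (S)-Boc-amino ester F2. HCl in dioxane gives the amine hydrochloride F3, and EDC/HOBt coupling with commercial N-Boc-4-iodo-L-phenylalanine gives the dipeptide F4. TFA followed by Et3N in MeOH leads, through the free amine F5, to the cis-diketopiperazine F6. BH3·THF reduces it to the cis-piperazine F7, and Boc2O caps this as the di-Boc seco compound F8. An intramolecular Ullmann etherification (CuBr·SMe2, Cs2CO3, pyridine, high dilution, heat) between the ring A phenol and the ring B iodide, a known closure for 14-membered para/meta-cyclophane diaryl ethers, then gives 15. The substrate no longer holds an epimerisable centre.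

2. Step 9.
- What may go wrong: the protonated lactim ethers may be opened by ethanol before hydride arrives, reduction may stall halfway, or the diamine may be held back as a borane complex.
- Fallback from 13 back to 15: dry HCl in dioxane at 50 °C dealkylates both imidate hydrochlorides at O–CH3 (Pinner-salt cleavage by chloride) to the bridged diketopiperazine F9. BH3·THF at reflux followed by acidic methanolysis reduces both lactams to 14, and Boc2O gives 15.

3. Step 12.
- What may go wrong: the polar triamine may be air-oxidised or stay undissolved before it condenses, the hydrogen-bonded imine may resist ring closure, or the oxidant may attack the electron-rich phenol.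
- Fallback from 17 back to 20, redox-neutral in the ring-forming event: Pinnick oxidation (NaClO2, NaH2PO4, 2-methyl-2-butene, t-BuOH–H2O) gives the salicylic acid F10. EDC/HOBt acylation of the 5-amino group of 18 (i-Pr2NEt, DMF) gives the 5-acylaminopyrimidinone F11. Cyclodehydration with aqueous NaOH in EtOH at reflux (classical Traube closure), which the Boc groups tolerate, gives 20.

Further compounds
F1 | step 8 | methyl (Z)-2-(Boc-amino)-3-[4-(benzyloxy)-3-hydroxyphenyl]acrylate | COC(=O)/C(NC(=O)OC(C)(C)C)=C/c1ccc(OCc2ccccc2)c(O)c1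
F2 | step 8 | methyl (S)-2-(Boc-amino)-3-[4-(benzyloxy)-3-hydroxyphenyl]propanoate | COC(=O)[C@H](Cc1ccc(OCc2ccccc2)c(O)c1)NC(=O)OC(C)(C)C
F3 | step 8 | methyl (S)-2-amino-3-[4-(benzyloxy)-3-hydroxyphenyl]propanoate hydrochloride | Cl.COC(=O)[C@@H](N)Cc1ccc(OCc2ccccc2)c(O)c1
F4 | step 8 | Boc-L-Phe(4-I)-L-[4-(benzyloxy)-3-hydroxy]Phe-OMe | CC(C)(C)OC(=O)N[C@@H](Cc1ccc(I)cc1)C(=O)N[C@@H](Cc1ccc(OCc2ccccc2)c(O)c1)C(=O)OC
F5 | step 8 | H-L-Phe(4-I)-L-[4-(benzyloxy)-3-hydroxy]Phe-OMe, free amine | N[C@@H](Cc1ccc(I)cc1)C(=O)N[C@@H](Cc1ccc(OCc2ccccc2)c(O)c1)C(=O)OC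
F6 | step 8 | (3S,6S)-3-[4-(benzyloxy)-3-hydroxybenzyl]-6-(4-iodobenzyl)piperazine-2,5-dione | O=C1N[C@@H](Cc2ccc(I)cc2)C(=O)N[C@H]1Cc1ccc(OCc2ccccc2)c(O)c1
F7 | step 8 | (2S,5S)-2-[4-(benzyloxy)-3-hydroxybenzyl]-5-(4-iodobenzyl)piperazine | Ic1ccc(cc1)C[C@H]1CN[C@H](CN1)Cc1ccc(OCc2ccccc2)c(O)c1
F8 | step 8 | N,N'-di-Boc derivative of F7 | Ic1ccc(cc1)C[C@H]1CN(C(=O)OC(C)(C)C)[C@H](CN1C(=O)OC(C)(C)C)Cc1ccc(OCc2ccccc2)c(O)c1
F9 | step 9 | bridged (3S,6S)-diketopiperazine cyclophane, O-benzyl ether | c1ccccc1COc1ccc2cc1Oc1ccc(cc1)C[C@H]1C(=O)N[C@H](C(=O)N1)C2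
F10 | step 12 | N,N'-di-Boc cyclophane salicylic acid | OC(=O)c1cc2cc(c1O)Oc1ccc(cc1)C[C@H]1CN(C(=O)OC(C)(C)C)[C@H](CN1C(=O)OC(C)(C)C)C2
F11 | step 12 | 5-(aroylamino)-2,6-diaminopyrimidin-4(3H)-one from F10 | Nc1nc(N)c(NC(=O)c2cc3cc(c2O)Oc2ccc(cc2)C[C@H]2CN(C(=O)OC(C)(C)C)[C@H](CN2C(=O)OC(C)(C)C)C3)c(=O)[nH]1
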